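Ring C of the target (O1, C2, C3, C4, C4a, C8a) is read as the furanone ring of a 2-arylcoumaranone enlarged by one carbon, C3, which lies between C2 and the carbonyl carbon C4 and bears the 3-hydroxyl. Everything rests on excising C3: dibromocarbene is added across the C2=C3 enol-ether bond of a 2-aryl-3-silyloxybenzofuran, and collapse of the adduct forms C2–C3 and C3–C4 of the flavone, turns the furan into the pyranone and leaves bromine on C3 for later exchange to hydroxyl. The precursor, made by telescoped α-arylation and O-silylation of 4,6,7-trimethoxycoumaranone, carries the 2'-oxygen as a benzyl ether and the 5-oxygen as a methyl ether.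

Key step: step 5

Assumption: in the Friedel–Crafts step the methoxy group that is cleaved is the crowded one, flanked by the new acyl group and a neighbouring methoxy group, as expected for chelation-assisted cleavage in congested ortho-methoxy aryl ketones.

Step 1
Reactants: 1 1,2,3,5-tetramethoxybenzene; 2 chloroacetyl chloride
Product: 3 2-chloro-1-(2-hydroxy-3,4,6-trimethoxyphenyl)ethan-1-one
Conditions: ClCH2COCl, AlCl3, CH2Cl2, 0 °C → rt; aq. HCl work-up
Reagents that add atoms: chloroacetyl chloride (compound 2), O=C(Cl)CCl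
Why: Friedel–Crafts acylation occurs at the only kind of free ring position, and the aluminium chelate of the new ketone then cleaves the crowded ortho-methoxy group (chelation-assisted Lewis-acid ether cleavage), which frees the phenol needed for ring closure and avoids a separate α-halogenation on an electron-rich ring.

Step 2
Reactants: 3 2-chloro-1-(2-hydroxy-3,4,6-trimethoxyphenyl)ethan-1-one
Product: 4 4,6,7-trimethoxy-1-benzofuran-3(2H)-one
Conditions: NaOAc, EtOH, reflux
Reagents that add atoms: none
Why: Intramolecular Williamson etherification, a favoured 5-exo-tet displacement of the primary α-chloride by the phenoxide under a base too weak to cause aldol self-condensation of the coumaranone.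

Step 3
Reactants: 5 2-bromo-5-methoxyphenol
Product: 6 2-(benzyloxy)-1-bromo-4-methoxybenzene
Conditions: BnBr, K2CO3, DMF, rt
Reagents that add atoms: benzyl bromide, BrCc1ccccc1
Why: Williamson ether synthesis on a phenol; the benzyl ether tolerates the basic steps that follow and is removed together with the 5-O-methyl group in the last step.

Step 4
Reactants: 4 4,6,7-trimethoxy-1-benzofuran-3(2H)-one; 6 2-(benzyloxy)-1-bromo-4-methoxybenzene
Product: 8 tert-butyl({2-[2-(benzyloxy)-4-methoxyphenyl]-4,6,7-trimethoxy-1-benzofuran-3-yl}oxy)dimethylsilane, via sodium benzofuran-3-olate 7 (not isolated)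
Conditions: Pd2(dba)3 (cat.), XPhos, NaOtBu, toluene, 80 °C; then TBSCl, THF, 0 °C → rt
Reagents that add atoms: tert-butyldimethylsilyl chloride, CC(C)(C)[Si](C)(C)Cl
Why: Palladium-catalysed ketone α-arylation, in which the sodium enolate of 4 couples with the aryl bromide through a zerovalent palladium/biarylphosphine catalyst and the more acidic product stays as enolate 7, whose O-silylation in the same flask is driven by aromatisation to the benzofuran and spares isolation of the air-sensitive 2-arylcoumaranone.

Step 5
Reactants: 8 tert-butyl({2-[2-(benzyloxy)-4-methoxyphenyl]-4,6,7-trimethoxy-1-benzofuran-3-yl}oxy)dimethylsilane; 9 bromoform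
Product: 12 2-[2-(benzyloxy)-4-methoxyphenyl]-3-bromo-5,7,8-trimethoxy-4H-chromen-4-one, via dibromocyclopropane adduct 10 (not isolated), via 3-bromo-4-silyloxyflavylium bromide 11 (not isolated)
Conditions: CHBr3, KOtBu, toluene–hexane, −30 °C → rt; aq. NaHCO3 work-up
Reagents that add atoms: bromoform (compound 9), BrC(Br)Br
Why: Proposed new method: KOtBu α-eliminates HBr from bromoform and the electrophilic dibromocarbene adds in a concerted [2+1] cheletropic step across benzofuran C2=C3 of 8 to give the cis-fused cyclopropane 10; its endo bromide then ionises while the shared C–C bond opens in a disrotatory two-electron electrocyclic fashion, pushed by the lone pairs of O1 and of the silyloxy oxygen, to the flavylium ion 11, and bromide takes the silyl group from oxygen to unveil the C4 carbonyl of 12. The closest known reaction types are the dihalocarbene ring expansion of cyclic silyl enol ethers to 2-halo-enones and the Ciamician–Dennstedt one-carbon expansion of indoles and benzofurans, neither of which has been shown to turn a 3-silyloxybenzofuran into a 3-haloflavone. The six-membered ring C is closed by ring expansion and not by an end-to-end cyclisation: the three-membered ring forms by cycloaddition, and cleavage of the zero-atom bridge of the bicyclo[3.1.0] adduct merges the furan and the cyclopropane into the pyranone, the carbene carbon becoming C3 with new bonds to C2 and C4. No stereocentre is created in 12, because both sp3 ring-fusion carbons of racemic 10 return to sp2. The step needs chemoselective attack on the furan enol ether rather than on the alkoxy-substituted benzene rings or the benzylic C–H bonds, and this is secured by the two oxygen donors on C2=C3, which make it by far the most nucleophilic π bond present. It also needs the silyl ether to outlast the alkoxide until the carbene has added, which the bulky tert-butyldimethylsilyl group, the low temperature and the hydrocarbon medium are chosen to ensure.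

Step 6
Reactants: 12 2-[2-(benzyloxy)-4-methoxyphenyl]-3-bromo-5,7,8-trimethoxy-4H-chromen-4-one
Product: 14 2-[2-(benzyloxy)-4-methoxyphenyl]-3-hydroxy-5,7,8-trimethoxy-4H-chromen-4-one, via flavone 3-boronic ester 13 (not isolated)
Conditions: B2pin2, Pd(OAc)2 (cat.), SPhos, KOAc, 1,4-dioxane, 90 °C; then 30% aq. H2O2, NaHCO3, THF, 0 °C
Reagents that add atoms: hydrogen peroxide, OO (the C3 oxygen); bis(pinacolato)diboron, CC1(C)OB(OC1(C)C)B1OC(C)(C)C(C)(C)O1 (its boron stays only in 13)
Why: Miyaura borylation of the C3–Br bond (oxidative addition to zerovalent palladium, acetate-assisted transmetalation from the diboron) gives the alkenyl boronate 13, whose C–B bond is oxidised by peroxide through 1,2-migration from boron to oxygen under bicarbonate buffering, which avoids the hydroxide-induced opening of the pyranone that a direct hydroxide displacement would risk.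

Step 7
Reactants: 14 2-[2-(benzyloxy)-4-methoxyphenyl]-3-hydroxy-5,7,8-trimethoxy-4H-chromen-4-one
Product: 15 3,5-dihydroxy-2-(2-hydroxy-4-methoxyphenyl)-7,8-dimethoxy-4H-chromen-4-one (3,5,2'-trihydroxy-7,8,4'-trimethoxyflavone)
Conditions: BCl3 (excess), C6HMe5, CH2Cl2, −78 → 0 °C; MeOH, aq. HCl work-up
Reagents that add atoms: none
Why: Lewis-acid ether cleavage with BCl3, in which the benzyl ether is cleaved with pentamethylbenzene trapping the benzyl cation and the 5-O-methyl group is removed selectively because only it forms a six-membered boron chelate with the C4 carbonyl, so the 7-, 8- and 4'-methyl ethers should persist at 0 °C.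

Compound list
1 | 1,2,3,5-tetramethoxybenzene | COc1cc(OC)c(OC)c(OC)c1 | starting material
2 | chloroacetyl chloride | O=C(Cl)CCl | starting material
3 | 2-chloro-1-(2-hydroxy-3,4,6-trimethoxyphenyl)ethan-1-one | COc1cc(OC)c(C(=O)CCl)c(O)c1OC | intermediate
4 | 4,6,7-trimethoxy-1-benzofuran-3(2H)-one | COc1cc(OC)c2c(c1OC)OCC2=O | intermediate
5 | 2-bromo-5-methoxyphenol | COc1ccc(Br)c(O)c1 | starting material
6 | 2-(benzyloxy)-1-bromo-4-methoxybenzene | COc1ccc(Br)c(OCc2ccccc2)c1 | intermediate
7 | sodium 2-[2-(benzyloxy)-4-methoxyphenyl]-4,6,7-trimethoxy-1-benzofuran-3-olate (enolate of the 2-arylcoumaranone, not isolated) | COc1ccc(-c2oc3c(OC)c(OC)cc(OC)c3c2[O-])c(OCc2ccccc2)c1.[Na+] | intermediate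
8 | tert-butyl({2-[2-(benzyloxy)-4-methoxyphenyl]-4,6,7-trimethoxy-1-benzofuran-3-yl}oxy)dimethylsilane | COc1ccc(-c2oc3c(OC)c(OC)cc(OC)c3c2O[Si](C)(C)C(C)(C)C)c(OCc2ccccc2)c1 | intermediate
9 | bromoform | BrC(Br)Br | starting material
10 | 1a-[2-(benzyloxy)-4-methoxyphenyl]-1,1-dibromo-6b-[(tert-butyldimethylsilyl)oxy]-3,4,6-trimethoxy-1a,6b-dihydro-1H-cyclopropa[b][1]benzofuran (CBr2 bridging old C2 and C3; cis ring fusion, racemic, one enantiomer drawn; not isolated) | COc1ccc([C@]23Oc4c(OC)c(OC)cc(OC)c4[C@@]2(O[Si](C)(C)C(C)(C)C)C3(Br)Br)c(OCc2ccccc2)c1 | intermediate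
11 | 2-[2-(benzyloxy)-4-methoxyphenyl]-3-bromo-4-[(tert-butyldimethylsilyl)oxy]-5,7,8-trimethoxychromenylium bromide (not isolated) | COc1ccc(-c2[o+]c3c(OC)c(OC)cc(OC)c3c(O[Si](C)(C)C(C)(C)C)c2Br)c(OCc2ccccc2)c1.[Br-] | intermediate
12 | 2-[2-(benzyloxy)-4-methoxyphenyl]-3-bromo-5,7,8-trimethoxy-4H-chromen-4-one | COc1ccc(-c2oc3c(OC)c(OC)cc(OC)c3c(=O)c2Br)c(OCc2ccccc2)c1 | intermediate
13 | 2-[2-(benzyloxy)-4-methoxyphenyl]-5,7,8-trimethoxy-3-(4,4,5,5-tetramethyl-1,3,2-dioxaborolan-2-yl)-4H-chromen-4-one (not isolated) | COc1ccc(-c2oc3c(OC)c(OC)cc(OC)c3c(=O)c2B4OC(C)(C)C(C)(C)O4)c(OCc2ccccc2)c1 | intermediate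
14 | 2-[2-(benzyloxy)-4-methoxyphenyl]-3-hydroxy-5,7,8-trimethoxy-4H-chromen-4-one | COc1ccc(-c2oc3c(OC)c(OC)cc(OC)c3c(=O)c2O)c(OCc2ccccc2)c1 | intermediate
15 | 3,5-dihydroxy-2-(2-hydroxy-4-methoxyphenyl)-7,8-dimethoxy-4H-chromen-4-one (no stereocentres) | COc1ccc(-c2oc3c(OC)c(OC)cc(O)c3c(=O)c2O)c(O)c1 | target

Total step count: 7. Longest linear sequence: 6 steps (steps 1, 2, 4, 5, 6 and 7); step 3 is a one-step branch.

Steps most likely to fail

Step 5 (ring expansion). The carbene may be quenched by alkoxide or tert-butanol before it reaches the crowded, tetrasubstituted C2=C3 bond. The alkoxide may also strip the silyl group first, so that the free enolate is C-alkylated instead of cyclopropanated. A third risk is that the adduct opens at an outer cyclopropane bond instead of the shared one, so that no ring expansion takes place. The fallback uses known chalcone chemistry, sets out from 1 and 6 and returns to the route at 14. Friedel–Crafts acetylation of 1 (AcCl, AlCl3, CH2Cl2) with the same ortho-demethylation should give 1-(2-hydroxy-3,4,6-trimethoxyphenyl)ethan-1-one F1. Bromine–lithium exchange on 6 (n-BuLi, THF, −78 °C) gives [2-(benzyloxy)-4-methoxyphenyl]lithium F2, which DMF formylates to 2-(benzyloxy)-4-methoxybenzaldehyde F3. Claisen–Schmidt condensation of F1 with F3 (KOH, EtOH, rt) should give (2E)-3-[2-(benzyloxy)-4-methoxyphenyl]-1-(2-hydroxy-3,4,6-trimethoxyphenyl)prop-2-en-1-one F4. Iodine-catalysed oxidative cyclisation in DMSO at 120 °C should close it to 2-[2-(benzyloxy)-4-methoxyphenyl]-5,7,8-trimethoxy-4H-chromen-4-one F5. Dimethyldioxirane in acetone should epoxidise C2=C3 to the racemic cis-fused 1a-[2-(benzyloxy)-4-methoxyphenyl]-3,4,6-trimethoxy-1a,7a-dihydro-7H-oxireno[2,3-b]chromen-7-one F6, and catalytic TsOH in CH2Cl2 isomerises this epoxide to 14. The Algar–Flynn–Oyamada oxidation of F4 is avoided on purpose, since a 6'-methoxy chalcone tends to give the aurone.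

Step 6 (bromide to hydroxyl). Oxidative addition and transmetalation may be slow at a carbon flanked by the carbonyl and an ortho-substituted aryl group, the boronate may lose boron by protonolysis at 90 °C, or the bromide may simply be reduced. The fallback sets out from 12 and returns at 14, replacing palladium catalysis by a low-temperature metalation so that the boron species is never heated. Bromine–magnesium exchange with iPrMgCl·LiCl (THF, −40 °C) should give chloro{2-[2-(benzyloxy)-4-methoxyphenyl]-5,7,8-trimethoxy-4-oxo-4H-chromen-3-yl}magnesium F7. Quenching with B(OMe)3 gives dimethyl {2-[2-(benzyloxy)-4-methoxyphenyl]-5,7,8-trimethoxy-4-oxo-4H-chromen-3-yl}boronate F8, which is oxidised in the same flask with H2O2/AcOH at 0 °C to 14.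

Step 4 (α-arylation and silylation). The electron-rich, ortho-alkoxy aryl bromide may couple sluggishly with the hindered enolate, the coumaranone may self-condense under the alkoxide base, or the enolate may be oxidised by adventitious air before it is silylated. The fallback sets out from 4 and returns at 8, reversing the order so that the aryl group is attached to an already aromatic, silylated benzofuran. O-Silylation of 4 (TBSOTf, Et3N, CH2Cl2, 0 °C) should give tert-butyl(dimethyl)[(4,6,7-trimethoxy-1-benzofuran-3-yl)oxy]silane F9. Deprotonation of the furan C2–H next to the ring oxygen (n-BuLi, THF, −78 °C) gives {3-[(tert-butyldimethylsilyl)oxy]-4,6,7-trimethoxy-1-benzofuran-2-yl}lithium F10, and transmetalation with ZnCl2 gives chloro{3-[(tert-butyldimethylsilyl)oxy]-4,6,7-trimethoxy-1-benzofuran-2-yl}zinc F11. Negishi coupling of F11 with 6 (Pd(OAc)2, SPhos, THF, 50 °C) gives 8.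

Further compounds
F1 | step 5 | 1-(2-hydroxy-3,4,6-trimethoxyphenyl)ethan-1-one | COc1cc(OC)c(C(C)=O)c(O)c1OC
F2 | step 5 | [2-(benzyloxy)-4-methoxyphenyl]lithium | COc1ccc([Li])c(OCc2ccccc2)c1
F3 | step 5 | 2-(benzyloxy)-4-methoxybenzaldehyde | COc1ccc(C=O)c(OCc2ccccc2)c1
F4 | step 5 | (2E)-3-[2-(benzyloxy)-4-methoxyphenyl]-1-(2-hydroxy-3,4,6-trimethoxyphenyl)prop-2-en-1-one | COc1ccc(/C=C/C(=O)c2c(O)c(OC)c(OC)cc2OC)c(OCc2ccccc2)c1
F5 | step 5 | 2-[2-(benzyloxy)-4-methoxyphenyl]-5,7,8-trimethoxy-4H-chromen-4-one | COc1ccc(-c2cc(=O)c3c(OC)cc(OC)c(OC)c3o2)c(OCc2ccccc2)c1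
F6 | step 5 | 1a-[2-(benzyloxy)-4-methoxyphenyl]-3,4,6-trimethoxy-1a,7a-dihydro-7H-oxireno[2,3-b]chromen-7-one (cis-fused, racemic, one enantiomer drawn) | COc1ccc([C@]23Oc4c(OC)c(OC)cc(OC)c4C(=O)[C@H]2O3)c(OCc2ccccc2)c1
F7 | step 6 | chloro{2-[2-(benzyloxy)-4-methoxyphenyl]-5,7,8-trimethoxy-4-oxo-4H-chromen-3-yl}magnesium | COc1ccc(-c2oc3c(OC)c(OC)cc(OC)c3c(=O)c2[Mg]Cl)c(OCc2ccccc2)c1
F8 | step 6 | dimethyl {2-[2-(benzyloxy)-4-methoxyphenyl]-5,7,8-trimethoxy-4-oxo-4H-chromen-3-yl}boronate | COc1ccc(-c2oc3c(OC)c(OC)cc(OC)c3c(=O)c2B(OC)OC)c(OCc2ccccc2)c1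
F9 | step 4 | tert-butyl(dimethyl)[(4,6,7-trimethoxy-1-benzofuran-3-yl)oxy]silane | COc1cc(OC)c2c(O[Si](C)(C)C(C)(C)C)coc2c1OC
F10 | step 4 | {3-[(tert-butyldimethylsilyl)oxy]-4,6,7-trimethoxy-1-benzofuran-2-yl}lithium | COc1cc(OC)c2c(O[Si](C)(C)C(C)(C)C)c([Li])oc2c1OC
F11 | step 4 | chloro{3-[(tert-butyldimethylsilyl)oxy]-4,6,7-trimethoxy-1-benzofuran-2-yl}zinc | COc1cc(OC)c2c(O[Si](C)(C)C(C)(C)C)c([Zn]Cl)oc2c1OC
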